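Everything rests on disconnecting the side chain at the benzylic bond C1'–C2' and at the C3'–CH3 bond. The feature used is the unit ring B–C1'H2–C2'H=C3'(CH3): an (E)-2-methylalk-1-enyl group on a benzylic carbon, so ring B (the benzoate ring) can enter as a benzylic chloride. In one operation a terminal alkyne is methylaluminated syn under zirconium catalysis and the resulting (E)-alkenylalane is coupled with the benzylic chloride by zerovalent nickel, creating both bonds and the 2'E geometry. The precursor is a C18 enyne that already holds ring A (the trimethylcyclohexene) and the 6'E alkene; its partner is a methyl benzoate with a silylated phenol ortho to CH2Cl.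

Key step: step 8

Assumption: side-chain locants C1' to C9' run from the benzylic carbon to the carbon attached to ring A, and (4-bromobut-1-yn-1-yl)trimethylsilane is taken as a purchasable reagent alongside dihydro-β-ionone, methyl 3-formyl-4-hydroxybenzoate and Me3Al.

**Step 1**
Reactants: 1 dihydro-β-ionone
Product: 3 2-(but-3-yn-1-yl)-1,3,3-trimethylcyclohex-1-ene, via enol phosphate 2 (not isolated)
Conditions: LiN(i-Pr)2 (1.05 equiv), THF, −78 °C; ClP(O)(OEt)2, −78 °C to rt; then LiN(i-Pr)2 (2.3 equiv), THF, −78 °C to rt; H2O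
Reagents that add atoms: none
Why: Kinetic deprotonation at the methyl group, O-phosphorylation and amide-induced 1,2-elimination of diethyl phosphate from the terminal enol phosphate (Negishi conversion of a methyl ketone into a terminal alkyne) should give the lithium acetylide, which the excess base protects from isomerisation until it is protonated on work-up, while the hindered ring alkene is untouched.

**Step 2**
Reactants: 3 2-(but-3-yn-1-yl)-1,3,3-trimethylcyclohex-1-ene; 4 trimethylaluminium
Product: 6 2-[(3E)-4-iodo-3-methylbut-3-en-1-yl]-1,3,3-trimethylcyclohex-1-ene, via alkenylalane 5 (not isolated)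
Conditions: Me3Al (2 equiv), Cp2ZrCl2 (0.25 equiv), CH2Cl2, 0 °C to rt; then I2, THF, −30 to 0 °C
Reagents that add atoms: trimethylaluminium 4, C[Al](C)C; iodine, II
Why: Zirconium-catalysed methylalumination (Negishi carboalumination) adds CH3 and aluminium syn with aluminium at the terminal carbon, and iodinolysis of the alkenyl C–Al bond with retention should give the E iodide, the tetrasubstituted ring alkene being inert to both reagents at low temperature.

**Step 3**
Reactants: 6 2-[(3E)-4-iodo-3-methylbut-3-en-1-yl]-1,3,3-trimethylcyclohex-1-ene; 7 (4-bromobut-1-yn-1-yl)trimethylsilane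
Product: 9 trimethyl[(5E)-6-methyl-8-(2,6,6-trimethylcyclohex-1-en-1-yl)oct-5-en-1-yn-1-yl]silane, via alkylzinc bromide 8 (not isolated)
Conditions: 7, Zn dust, LiCl, THF, 50 °C; then 6, Pd(PPh3)4 (5 mol%), THF, rt
Reagents that add atoms: none
Why: LiCl-promoted zinc insertion gives a homopropargylic zinc reagent that undergoes Negishi sp2–sp3 coupling with the alkenyl iodide under zerovalent palladium catalysis with retention of the E geometry, reductive elimination outpacing β-hydride elimination for this class of alkylzinc, and the silyl cap keeps the alkyne terminus from being metalated.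

**Step 4**
Reactants: 9 trimethyl[(5E)-6-methyl-8-(2,6,6-trimethylcyclohex-1-en-1-yl)oct-5-en-1-yn-1-yl]silane
Product: 10 2-[(3E)-3-methyloct-3-en-7-yn-1-yl]-1,3,3-trimethylcyclohex-1-ene
Conditions: K2CO3 (0.3 equiv), MeOH/THF, rt
Reagents that add atoms: none
Why: Base-catalysed methanolysis of the alkynyl C–Si bond (protiodesilylation) is selective and leaves both alkenes unchanged.

**Step 5**
Reactants: 11 methyl 3-formyl-4-hydroxybenzoate
Product: 12 methyl 3-formyl-4-[(triisopropylsilyl)oxy]benzoate
Conditions: i-Pr3SiCl, imidazole, DMF, rt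
Reagents that add atoms: triisopropylsilyl chloride, CC(C)[Si](Cl)(C(C)C)C(C)C
Why: Imidazole-mediated O-silylation of the acidic phenol installs a bulky silyl ether that masks the proton that would quench the alane, resists silyl migration and is removable without acid.

**Step 6**
Reactants: 12 methyl 3-formyl-4-[(triisopropylsilyl)oxy]benzoate
Product: 13 methyl 3-(hydroxymethyl)-4-[(triisopropylsilyl)oxy]benzoate
Conditions: NaBH4, THF/MeOH, −10 °C; aq. NH4Cl
Reagents that add atoms: none
Why: Borohydride reduction is chemoselective for the aryl aldehyde over the benzoate ester, and the low temperature together with the bulk of the triisopropylsilyl group should suppress O-to-O silyl migration to the new benzylic alkoxide.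

**Step 7**
Reactants: 13 methyl 3-(hydroxymethyl)-4-[(triisopropylsilyl)oxy]benzoate
Product: 15 methyl 3-(chloromethyl)-4-[(triisopropylsilyl)oxy]benzoate, via mesylate 14 (not isolated)
Conditions: MeSO2Cl, Et3N, CH2Cl2, 0 °C; then LiCl, DMF, rt
Reagents that add atoms: lithium chloride, [Li+].[Cl-]
Why: Sulfonylation of the primary benzylic alcohol followed by SN2 displacement with chloride proceeds under non-acidic, fluoride-free conditions that preserve the aryl silyl ether and the ester.

**Step 8**
Reactants: 10 2-[(3E)-3-methyloct-3-en-7-yn-1-yl]-1,3,3-trimethylcyclohex-1-ene; 4 trimethylaluminium; 15 methyl 3-(chloromethyl)-4-[(triisopropylsilyl)oxy]benzoate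
Product: 17 methyl 3-[(2E,6E)-3,7-dimethyl-9-(2,6,6-trimethylcyclohex-1-en-1-yl)nona-2,6-dien-1-yl]-4-[(triisopropylsilyl)oxy]benzoate, via dienylalane 16 (not isolated)
Conditions: Me3Al (2 equiv), Cp2ZrCl2 (0.25 equiv), ClCH2CH2Cl, rt; volatiles removed in vacuo, THF; then 15, NiCl2(PPh3)2 (5 mol%) pre-reduced with n-BuLi (10 mol%) to zerovalent nickel, 0 °C to rt
Reagents that add atoms: trimethylaluminium 4, C[Al](C)C
Why: Cp2ZrCl2 and Me3Al form a methylzirconium–aluminium species that adds CH3 and metal syn across the terminal C≡C of 10, CH3 to the internal carbon (future C3') and aluminium to the terminal carbon (future C2'), giving the (1E)-alkenyl dimethylalane 16. Zerovalent nickel then inserts into the benzylic C–Cl bond of 15, the alkenyl group passes from aluminium to nickel, and reductive elimination forms C1'–C2' with retention of the alkene geometry. The closest known reaction type is the Negishi zirconium-catalysed carboalumination joined to the nickel-catalysed coupling of alkenylalanes with benzylic chlorides, as applied to prenylated quinone and arene side chains. No ring is closed and no stereocentre is created; the only stereochemical element, the 2'E alkene, is fixed by syn carbometalation followed by stereoretentive transmetalation and reductive elimination. The step needs regioselective methyl delivery and chemoselectivity: the unhindered terminal alkyne with no nearby heteroatom places aluminium at the chain end, the tri- and tetrasubstituted alkenes do not carbometalate, and the methyl benzoate and aryl silyl ether are tolerated by the alkenylalane in THF. Stripping the excess Me3Al before the nickel catalyst is added suppresses competing methyl transfer to the benzylic carbon.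

**Step 9**
Reactants: 17 methyl 3-[(2E,6E)-3,7-dimethyl-9-(2,6,6-trimethylcyclohex-1-en-1-yl)nona-2,6-dien-1-yl]-4-[(triisopropylsilyl)oxy]benzoate
Product: 19 cacospongin D, via cacospongin D methyl ester 18 (not isolated)
Conditions: n-Bu4NF, THF, 0 °C; then LiOH, MeOH/H2O, 50 °C; 1 M HCl to pH 3, 0 °C
Reagents that add atoms: lithium hydroxide, [Li+].[OH-]
Why: Fluoride cleaves the aryl O–Si bond and hydroxide then saponifies the methyl benzoate by acyl substitution in the same flask, and the basic medium with a brief cold acidification avoids acid-catalysed cyclisation of the phenol onto the C2'=C3' alkene.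

**Compound list**
1 | dihydro-β-ionone [4-(2,6,6-trimethylcyclohex-1-en-1-yl)butan-2-one] | CC(=O)CCC1=C(C)CCCC1(C)C | starting material
2 | diethyl 4-(2,6,6-trimethylcyclohex-1-en-1-yl)but-1-en-2-yl phosphate | C=C(CCC1=C(C)CCCC1(C)C)OP(=O)(OCC)OCC | intermediate
3 | 2-(but-3-yn-1-yl)-1,3,3-trimethylcyclohex-1-ene | CC1=C(CCC#C)C(C)(C)CCC1 | intermediate
4 | trimethylaluminium | C[Al](C)C | starting material
5 | dimethyl[(1E)-2-methyl-4-(2,6,6-trimethylcyclohex-1-en-1-yl)but-1-en-1-yl]alumane | CC1=C(CC/C(C)=C/[Al](C)C)C(C)(C)CCC1 | intermediate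
6 | 2-[(3E)-4-iodo-3-methylbut-3-en-1-yl]-1,3,3-trimethylcyclohex-1-ene | CC1=C(CC/C(C)=C/I)C(C)(C)CCC1 | intermediate
7 | (4-bromobut-1-yn-1-yl)trimethylsilane | C[Si](C)(C)C#CCCBr | starting material
8 | [4-(trimethylsilyl)but-3-yn-1-yl]zinc bromide | C[Si](C)(C)C#CCC[Zn]Br | intermediate
9 | trimethyl[(5E)-6-methyl-8-(2,6,6-trimethylcyclohex-1-en-1-yl)oct-5-en-1-yn-1-yl]silane | CC1=C(CC/C(C)=C/CCC#C[Si](C)(C)C)C(C)(C)CCC1 | intermediate
10 | 2-[(3E)-3-methyloct-3-en-7-yn-1-yl]-1,3,3-trimethylcyclohex-1-ene | CC1=C(CC/C(C)=C/CCC#C)C(C)(C)CCC1 | intermediate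
11 | methyl 3-formyl-4-hydroxybenzoate | COC(=O)c1ccc(O)c(C=O)c1 | starting material
12 | methyl 3-formyl-4-[(triisopropylsilyl)oxy]benzoate | COC(=O)c1ccc(O[Si](C(C)C)(C(C)C)C(C)C)c(C=O)c1 | intermediate
13 | methyl 3-(hydroxymethyl)-4-[(triisopropylsilyl)oxy]benzoate | COC(=O)c1ccc(O[Si](C(C)C)(C(C)C)C(C)C)c(CO)c1 | intermediate
14 | methyl 3-{[(methylsulfonyl)oxy]methyl}-4-[(triisopropylsilyl)oxy]benzoate | COC(=O)c1ccc(O[Si](C(C)C)(C(C)C)C(C)C)c(COS(C)(=O)=O)c1 | intermediate
15 | methyl 3-(chloromethyl)-4-[(triisopropylsilyl)oxy]benzoate | COC(=O)c1ccc(O[Si](C(C)C)(C(C)C)C(C)C)c(CCl)c1 | intermediate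
16 | [(1E,5E)-2,6-dimethyl-8-(2,6,6-trimethylcyclohex-1-en-1-yl)octa-1,5-dien-1-yl]dimethylalumane | CC1=C(CC/C(C)=C/CC/C(C)=C/[Al](C)C)C(C)(C)CCC1 | intermediate
17 | methyl 3-[(2E,6E)-3,7-dimethyl-9-(2,6,6-trimethylcyclohex-1-en-1-yl)nona-2,6-dien-1-yl]-4-[(triisopropylsilyl)oxy]benzoate | CC1=C(CC/C(C)=C/CC/C(C)=C/Cc2cc(C(=O)OC)ccc2O[Si](C(C)C)(C(C)C)C(C)C)C(C)(C)CCC1 | intermediate
18 | cacospongin D methyl ester [methyl 3-[(2E,6E)-3,7-dimethyl-9-(2,6,6-trimethylcyclohex-1-en-1-yl)nona-2,6-dien-1-yl]-4-hydroxybenzoate] | CC1=C(CC/C(C)=C/CC/C(C)=C/Cc2cc(C(=O)OC)ccc2O)C(C)(C)CCC1 | intermediate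
19 | cacospongin D [3-[(2E,6E)-3,7-dimethyl-9-(2,6,6-trimethylcyclohex-1-en-1-yl)nona-2,6-dien-1-yl]-4-hydroxybenzoic acid] | CC1=C(CC/C(C)=C/CC/C(C)=C/Cc2cc(C(=O)O)ccc2O)C(C)(C)CCC1 | target

Total step count: 9. Longest linear sequence: 6 steps (steps 1, 2, 3, 4, 8, 9 from dihydro-β-ionone); the arene branch (steps 5, 6, 7) joins at step 8.

**Steps most likely to fail**

Step 8. The coupling may be eroded by transfer of a methyl group from residual methylaluminium species to the benzylnickel intermediate, by reductive homocoupling of the benzylic chloride, or by slow attack of aluminium reagents on the ester. The fallback reverses the polarity of the partners and removes aluminium from the bond-forming event. Setting out from enyne 10, the same methylalumination is quenched with iodine to give 2-[(3E,7E)-8-iodo-3,7-dimethylocta-3,7-dien-1-yl]-1,3,3-trimethylcyclohex-1-ene F1. Chloride 15 is converted with Zn dust and LiCl in THF into {5-(methoxycarbonyl)-2-[(triisopropylsilyl)oxy]benzyl}zinc chloride F2. Negishi coupling of F1 with F2 under Pd(PPh3)4 catalysis should then form the same C1'–C2' bond with retention and return to 17.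

Step 3. Zinc insertion may be sluggish, the alkylzinc may be protonated, or β-hydride elimination at the alkylpalladium stage may give reduced or isomerised material instead of the 1,5-enyne. The fallback builds the two-carbon spacer by epoxide opening and attaches the alkyne by SN2 substitution. Setting out from alkyne 3, methylalumination as in step 2 gives alane 5, which is turned into the alanate with n-BuLi and opened with ethylene oxide to (3E)-4-methyl-6-(2,6,6-trimethylcyclohex-1-en-1-yl)hex-3-en-1-ol F3. I2, PPh3 and imidazole in CH2Cl2 convert it into 2-[(3E)-6-iodo-3-methylhex-3-en-1-yl]-1,3,3-trimethylcyclohex-1-ene F4. Displacement with lithium (trimethylsilyl)acetylide in THF/DMPU (−78 °C to rt) rejoins the route at 9.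

Step 1. Enolisation may not be fully regioselective, and the elimination may partly drift to an allene or internal alkyne, so the terminal alkyne would be contaminated or formed inefficiently. The fallback avoids enolate regiochemistry by degrading the ketone by one carbon and homologating. Setting out from 1, haloform cleavage with NaOBr (Br2, NaOH, dioxane/H2O, 0 °C) gives 3-(2,6,6-trimethylcyclohex-1-en-1-yl)propanoic acid F5. LiAlH4 in THF reduces it to 3-(2,6,6-trimethylcyclohex-1-en-1-yl)propan-1-ol F6. Dess–Martin periodinane in CH2Cl2 gives 3-(2,6,6-trimethylcyclohex-1-en-1-yl)propanal F7. Seyferth–Gilbert homologation with the Ohira–Bestmann reagent (dimethyl (1-diazo-2-oxopropyl)phosphonate, K2CO3, MeOH, rt) returns to alkyne 3.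

**Further compounds**
F1 | step 8 | 2-[(3E,7E)-8-iodo-3,7-dimethylocta-3,7-dien-1-yl]-1,3,3-trimethylcyclohex-1-ene | CC1=C(CC/C(C)=C/CC/C(C)=C/I)C(C)(C)CCC1
F2 | step 8 | {5-(methoxycarbonyl)-2-[(triisopropylsilyl)oxy]benzyl}zinc chloride | COC(=O)c1ccc(O[Si](C(C)C)(C(C)C)C(C)C)c(C[Zn]Cl)c1
F3 | step 3 | (3E)-4-methyl-6-(2,6,6-trimethylcyclohex-1-en-1-yl)hex-3-en-1-ol | CC1=C(CC/C(C)=C/CCO)C(C)(C)CCC1
F4 | step 3 | 2-[(3E)-6-iodo-3-methylhex-3-en-1-yl]-1,3,3-trimethylcyclohex-1-ene | CC1=C(CC/C(C)=C/CCI)C(C)(C)CCC1
F5 | step 1 | 3-(2,6,6-trimethylcyclohex-1-en-1-yl)propanoic acid | CC1=C(CCC(=O)O)C(C)(C)CCC1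
F6 | step 1 | 3-(2,6,6-trimethylcyclohex-1-en-1-yl)propan-1-ol | CC1=C(CCCO)C(C)(C)CCC1
F7 | step 1 | 3-(2,6,6-trimethylcyclohex-1-en-1-yl)propanal | CC1=C(CCC=O)C(C)(C)CCC1
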